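**Assumption:** Plagilin has no stereocentre and its biaryl axis carries only two ortho substituents, so it rotates freely and the molecule is achiral; no enantiocontrol is needed.

## Retrosynthetic overview

1. Plagilin ⇒ one global hydrogenation (C=C saturation plus O-debenzylation) of a tetra-O-benzyl bis-(Z)-stilbene; benzyl ethers on the catechols keep them distinct from the two aryl methyl ethers.
2. Bis-stilbene ⇒ two-fold protodecarboxylation of a bis(α-aryl acrylic acid).
3. Key disconnection: both ArCH=C(Ar')CO2H bonds ⇒ two-fold Perkin-type intermolecular aldol condensation of a tetrabenzyloxy-biphenyl-2,2'-dicarbaldehyde with 3-methoxyphenylacetic acid.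
4. Dialdehyde ⇒ Ullmann homocoupling of 2-bromo-4,5-bis(benzyloxy)benzaldehyde ⇒ bromination and benzylation of 3,4-dihydroxybenzaldehyde.
5. No ring is built: all benzene rings are bought; the biaryl bond is made first, then the two C2 bridges.

## Route

**Step 1**
Reactants: 1 3,4-dihydroxybenzaldehyde
Product: 2 3,4-bis(benzyloxy)benzaldehyde
Conditions: BnBr (2.4 equiv), K2CO3 (3 equiv), DMF, 60 °C
Reagents that add atoms: benzyl bromide BrCc1ccccc1
Why: Williamson ether synthesis, in which K2CO3 deprotonates both acidic phenols and the phenoxides displace bromide from the reactive benzylic halide while the aldehyde is untouched.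

**Step 2**
Reactants: 2 3,4-bis(benzyloxy)benzaldehyde
Product: 3 4,5-bis(benzyloxy)-2-bromobenzaldehyde
Conditions: Br2 (1.1 equiv), NaOAc, AcOH, rt
Reagents that add atoms: bromine BrBr
Why: Electrophilic aromatic bromination goes to the position para to the 3-benzyloxy group (ortho to CHO), the only unhindered alkoxy-activated site, as is well known for 3,4-dialkoxybenzaldehydes.

**Step 3**
Reactants: 3 4,5-bis(benzyloxy)-2-bromobenzaldehyde (two molecules)
Product: 4 4,4',5,5'-tetrakis(benzyloxy)-[1,1'-biphenyl]-2,2'-dicarbaldehyde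
Conditions: activated Cu powder (4 equiv), DMF, 150 °C, N2
Reagents that add atoms: none
Why: Classical Ullmann biaryl homocoupling, in which the ortho-formyl group activates the C–Br bond toward copper and the symmetry of the product means only one biaryl can form.

**Step 4**
Reactants: 4 4,4',5,5'-tetrakis(benzyloxy)-[1,1'-biphenyl]-2,2'-dicarbaldehyde; 5 2-(3-methoxyphenyl)acetic acid (2.6 equiv)
Product: 7 (2E,2'E)-3,3'-[4,4',5,5'-tetrakis(benzyloxy)-[1,1'-biphenyl]-2,2'-diyl]bis[2-(3-methoxyphenyl)prop-2-enoic acid], via acetic 2-(3-methoxyphenyl)acetic anhydride 6 (not isolated)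
Conditions: Ac2O, Et3N, 110 °C, 16 h; then H2O, acidic work-up
Reagents that add atoms: acetic anhydride CC(=O)OC(C)=O (its acetyl group sits only in intermediate 6 and leaves again as acetic acid; none of its atoms remain in 7)
Why: Perkin (Oglialoro) condensation, an intermolecular aldol condensation in which Et3N enolises mixed anhydride 6, the enolate adds to each non-enolisable aldehyde of 4, and acyl transfer followed by E1cB loss of acetate gives the (E)-acid with the two aryl groups cis.

**Step 5**
Reactants: 7 the bis(acrylic acid) from step 4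
Product: 8 4,4',5,5'-tetrakis(benzyloxy)-2,2'-bis[(Z)-2-(3-methoxyphenyl)ethenyl]-1,1'-biphenyl
Conditions: Cu powder (cat.), quinoline, 200 °C, N2, 2 h
Reagents that add atoms: none
Why: Copper-catalysed protodecarboxylation of an α-aryl cinnamic acid proceeds through a vinylcopper species with retention, giving the (Z)-stilbenes, whose geometry is erased in the next step anyway.

**Step 6**
Reactants: 8 the tetra-O-benzyl bis-(Z)-stilbene from step 5
Product: 9 Plagilin, 6,6'-bis[2-(3-methoxyphenyl)ethyl]-[1,1'-biphenyl]-3,3',4,4'-tetrol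
Conditions: H2 (1–3 atm), 10% Pd/C, THF/MeOH, rt; filtration and concentration under Ar
Reagents that add atoms: none
Why: Heterogeneous catalytic hydrogenation saturates both stilbene double bonds and hydrogenolysis cleaves the four benzylic C–O bonds, while the aryl methyl ethers and the biaryl are inert and no stereocentre is created.

## Compound list

1 | 3,4-dihydroxybenzaldehyde | O=Cc1ccc(O)c(O)c1 | starting material
2 | 3,4-bis(benzyloxy)benzaldehyde | O=Cc1ccc(OCc2ccccc2)c(OCc2ccccc2)c1 | intermediate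
3 | 4,5-bis(benzyloxy)-2-bromobenzaldehyde | O=Cc1cc(OCc2ccccc2)c(OCc2ccccc2)cc1Br | intermediate
4 | 4,4',5,5'-tetrakis(benzyloxy)-[1,1'-biphenyl]-2,2'-dicarbaldehyde | O=Cc1cc(OCc2ccccc2)c(OCc2ccccc2)cc1-c1cc(OCc2ccccc2)c(OCc2ccccc2)cc1C=O | intermediate
5 | 2-(3-methoxyphenyl)acetic acid | COc1cccc(CC(=O)O)c1 | starting material
6 | acetic 2-(3-methoxyphenyl)acetic anhydride | COc1cccc(CC(=O)OC(C)=O)c1 | intermediate (not isolated)
7 | (2E,2'E)-3,3'-[4,4',5,5'-tetrakis(benzyloxy)-[1,1'-biphenyl]-2,2'-diyl]bis[2-(3-methoxyphenyl)prop-2-enoic acid] | OC(=O)/C(=C/c1cc(OCc2ccccc2)c(OCc2ccccc2)cc1-c1cc(OCc2ccccc2)c(OCc2ccccc2)cc1/C=C(/C(=O)O)c1cccc(OC)c1)c1cccc(OC)c1 | intermediate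
8 | 4,4',5,5'-tetrakis(benzyloxy)-2,2'-bis[(Z)-2-(3-methoxyphenyl)ethenyl]-1,1'-biphenyl | COc1cccc(/C=C\c2cc(OCc3ccccc3)c(OCc3ccccc3)cc2-c2cc(OCc3ccccc3)c(OCc3ccccc3)cc2/C=C\c2cccc(OC)c2)c1 | intermediate
9 | Plagilin, 6,6'-bis[2-(3-methoxyphenyl)ethyl]-[1,1'-biphenyl]-3,3',4,4'-tetrol | COc1cccc(CCc2cc(O)c(O)cc2-c2cc(O)c(O)cc2CCc2cccc(OC)c2)c1 | target

## Summary

Total step count: 6.
Longest linear sequence: 6 steps (1 → 2 → 3 → 4 → 7 → 8 → 9); acid 5 is bought.

## Steps most likely to fail, with fallbacks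

**Step 4 (two-fold Perkin condensation).** The aldehydes are electron-rich and hindered, two condensations are needed, and a biphenyl-2,2'-dicarbaldehyde can be diverted by an intramolecular second aldol into a seven-membered ring. The fallback sets out from 3 and comes back at 8. The same Perkin condensation is run on the monomeric bromoaldehyde 3 with acid 5 (Ac2O, Et3N, 110 °C; 6 forms again in the flask) to give (E)-3-[4,5-bis(benzyloxy)-2-bromophenyl]-2-(3-methoxyphenyl)prop-2-enoic acid F2. Decarboxylation with Cu powder in quinoline at 200 °C gives 1,2-bis(benzyloxy)-4-bromo-5-[(Z)-2-(3-methoxyphenyl)ethenyl]benzene F3. Reductive homocoupling of F3 (NiCl2(PPh3)2 cat., Zn dust, Et4NI, THF, 50 °C) builds the biaryl bond last and delivers 8.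

**Step 5 (two-fold decarboxylation at 200 °C).** Four aryl benzyl ethers must survive hot quinoline, and two carboxyl groups must both leave. The fallback sets out from 4 and comes back at 9, avoiding any carboxyl group. Horner–Wadsworth–Emmons olefination of dialdehyde 4 with commercial diethyl (3-methoxybenzyl)phosphonate (KOtBu, THF, 0 °C to rt) gives 4,4',5,5'-tetrakis(benzyloxy)-2,2'-bis[(E)-2-(3-methoxyphenyl)ethenyl]-1,1'-biphenyl F4. F4 is hydrogenated under the conditions of step 6 to give 9.

**Step 3 (Ullmann homocoupling).** Yields vary with the copper batch, and reductive debromination back to 2 competes. The fallback sets out from 3 and comes back at 4. Half of bromide 3 is borylated (bis(pinacolato)diboron, KOAc, PdCl2(dppf), dioxane, 85 °C) to 4,5-bis(benzyloxy)-2-(4,4,5,5-tetramethyl-1,3,2-dioxaborolan-2-yl)benzaldehyde F1. Suzuki–Miyaura cross-coupling of F1 with the other half of 3 (Pd(PPh3)4, aqueous K2CO3, toluene/EtOH, 90 °C) gives dialdehyde 4.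

## Further compounds

F1 | step 3 | 4,5-bis(benzyloxy)-2-(4,4,5,5-tetramethyl-1,3,2-dioxaborolan-2-yl)benzaldehyde | O=Cc1cc(OCc2ccccc2)c(OCc2ccccc2)cc1B1OC(C)(C)C(C)(C)O1
F2 | step 4 | (E)-3-[4,5-bis(benzyloxy)-2-bromophenyl]-2-(3-methoxyphenyl)prop-2-enoic acid | OC(=O)/C(=C/c1cc(OCc2ccccc2)c(OCc2ccccc2)cc1Br)c1cccc(OC)c1
F3 | step 4 | 1,2-bis(benzyloxy)-4-bromo-5-[(Z)-2-(3-methoxyphenyl)ethenyl]benzene | COc1cccc(/C=C\c2cc(OCc3ccccc3)c(OCc3ccccc3)cc2Br)c1
F4 | step 5 | 4,4',5,5'-tetrakis(benzyloxy)-2,2'-bis[(E)-2-(3-methoxyphenyl)ethenyl]-1,1'-biphenyl | COc1cccc(/C=C/c2cc(OCc3ccccc3)c(OCc3ccccc3)cc2-c2cc(OCc3ccccc3)c(OCc3ccccc3)cc2/C=C/c2cccc(OC)c2)c1
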